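84.3% of the substrate charged in the south-east run stands, by the readings, neither as substrate nor as single ring at 4.00 h, against 36.2% in the south-west run at 4.00 h.

| flask | substrate | remark | time |
|---|---|---|---|
| south-west | 0.074 M | run made earlier |  |
| north-east | 0.22 M | run made earlier |  |
| south-east | 1.1 M | run made earlier |  |
| winter | 0.25 M |  | 6.0 h |
| noon | 0.80 M |  | 6.0 h |
| autumn | 1.0 M |  | 6.0 h |
| summer | 0.060 M |  | 6.0 h |
| midnight | 0.12 M |  | 6.0 h |
| dawn | 0.080 M |  | 6.0 h |

| run | time / h | single ring / % | substrate / % |
|---|---|---|---|
| south-west | 0.333 | 6.1 | 80.7 |
| south-west | 0.667 | 15.9 | 69.6 |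
| south-west | 1.33 | 29.9 | 49.5 |
| south-west | 2.00 | 38.1 | 34.5 |
| south-west | 4.00 | 49.7 | 14.1 |
| north-east | 0.417 | 11.1 | 64.8 |
| north-east | 1.00 | 20.1 | 37.2 |
| north-east | 2.00 | 26.9 | 21.6 |
| north-east | 3.00 | 33.6 | 13.5 |
| north-east | 4.00 | 35.8 | 8.0 |
| south-east | 0.417 | 5.7 | 29.6 |
| south-east | 1.00 | 11.4 | 13.7 |
| south-east | 2.00 | 11.1 | 5.4 |
| south-east | 3.00 | 14.4 | 2.5 |
| south-east | 4.00 | 14.2 | 1.5 |

(standard deviation of a reading: 1 percentage point)

- the analysis behind the earlier runs scatters by 1 percentage point, standard deviation
- a reading or a percentage of single ring counts all its forms, free or not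

* the flasks put in order of amount of single ring, in percent of the substrate charged, best first, at 6.0 h (winter / noon / autumn / summer / midnight / dawn)
* the amount of single ring, in percent of the substrate charged of the flask you put first, at 6.0 h
* the amount of single ring, in percent of the substrate charged of the flask you put last, at 6.0 h

Substrate is the limiting reagent, and the ledger of each flask has three entries: substrate left, single ring and a rest. One first-order loss gives the same shares at any charge, but here the rest is larger at the larger charge. The reckoning therefore takes a first-order route to single ring and a second-order route to the rest. At substrate concentration C, single ring receives K/(K+C) of each mole used. Summed over a run: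

yield = (K / charge) · ln[(K + charge) / (K + substrate left)]

The last south-east reading, solved by two passes from a trial value equal to the south-west charge, gives:

K: 0.0609 M, then 0.0577 M

This K is the crossover concentration, the substrate concentration at which both routes take equal shares; it is a selectivity factor, read with the scatter of 1 percentage point. The last south-west reading then gives the clock of the first-order route:

left / (K + left) = charge / (K + charge) · exp(−k · time), with k = 0.325 h⁻¹

The reckoned books at 6.0 h, in percent of the charge:

summer: substrate 7.52%, single ring 61.3%, rest 31.2%

autumn: substrate 0.897%, single ring 15.9%, rest 83.2%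

The share K/(K+C) falls as C rises, so this reckoning ranks the flasks by charge, lowest first: summer, dawn, midnight, winter, noon, autumn.

The forecast gave summer > dawn > midnight > winter > noon > autumn, with 61% (55% to 67%) for summer and 15.5% (13.5% to 18%) for autumn, the latter lower than this reckoning's value, on the ground that “Selectivity is about K/(K+C), with K ≈ 0.057 M.”

The flasks give summer > dawn > midnight > winter > noon > autumn, with 62.5% in summer and 16.4% in autumn.

    crystals ⇌ single ring, rate k1*(cs1 - [single ring]) while solid is left; crystals form when [single ring] > cs1 (solubility = 0.0690 M, k = 0.00400 s⁻¹)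
    2 substrate → open dimer (k = 6.30 × 10⁻⁴ M⁻¹ s⁻¹)
    open dimer → ring dimer (k = 1.72 × 10⁻⁴ s⁻¹)
    substrate → single ring (k = 8.47 × 10⁻⁵ s⁻¹)
    substrate + open dimer → open trimer (k = 1.72 × 10⁻⁴ M⁻¹ s⁻¹)

At the start of summer, the step to single ring uses substrate 1.1 times as fast as the step to open dimer. At 6.00 h, summer holds substrate at 9.12% of its charge, which is 0.00547 M, and at that concentration the crossover concentration reckons single ring at 91.3% of each mole used.

For the neighbour of summer charged with 0.24 M, the same K and clock give substrate 3.12% and single ring 36.5%. At 6.00 h, that neighbour holds 3.87% substrate and 38.2% single ring.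

(The earlier runs and the new flask were generated by integration from invented constants.)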